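## Structural features

The target is a B-type procyanidin tetramer. It consists of four 5,7,3',4'-tetrahydroxyflavan-3-ol units (unit 1 at the top, unit 4 at the bottom), each with a phloroglucinol ring A, a catechol ring B and a dihydropyran ring C. The units are joined by three C(sp3)–C(sp2) bonds: C4(unit 1)–C6(unit 2), C4(unit 2)–C8(unit 3) and C4(unit 3)–C6(unit 4). Ring A of unit 2 therefore carries carbon at C4a and C6, and its ring oxygen O1 lies para to C6. Read literally, the SMILES gives these configurations:

- unit 1: (2R,3R,4R), 2,3-cis-3,4-cis (epicatechin, 4α bond)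
- unit 2: (2S,3S,4R), also all-cis but in the enantiomeric series (ent-epicatechin, 4β bond)
- unit 3: (2R,3R,4S), 2,3-cis-3,4-trans (epicatechin, natural 4β bond)
- unit 4: (2R,3R)-epicatechin

The eleven stereocentres form three contiguous C2–C3–C4 triads and one C2–C3 pair, and the two all-cis triads of opposite sense stand on either side of ring A of unit 2. The fragile points are the sixteen phenols (air oxidation, worst in base), C2 (epimerises in base through a ring B quinone methide once the phenols are free) and the three C4–aryl bonds (acid-labile by retro-Friedel–Crafts cleavage). The real difficulty is that the C4 cation of a 2,3-cis flavan is attacked anti to its 3-oxygen and prefers C8 of the partner. The usual coupling therefore gives 3,4-trans, 4→8 bonds from (2R) units, which is wrong for units 1 and 2 in relative configuration, in regiochemistry and, for unit 2, in absolute series.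

The key step exploits three features of rings A and C of unit 2. First, O1 is para to C6, so in a ring A precursor that already bears unit 1 the two carbons ortho to the future O1 are equivalent and either can become C4a. Second, C4 is bonded to C8 of unit 3 and can begin as an aldehyde carbon there. Third, H2, H3 and H4 lie on one face and can be delivered one after the other anti to the C4 aryl group. In one sentence: ring C of unit 2 is closed, and the two halves of the molecule are joined, by a reductive (3+3) annulation of the free para-phenol of a unit 1–ring A fragment onto an α-benzyloxychalcone whose β-carbon already sits on C8 of unit 3.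

## Logic of the disconnections

**25 to 24.** Cut: twenty O–CH2Ph bonds; a C8–Cl bond on unit 4 is added retrosynthetically. Reason: all oxidisable phenols and the four alcohols are masked by one group, and the chlorine silences the one ring A position that could compete in earlier steps. Gain: a robust, soluble, chromatographable precursor. Demand: a single neutral hydrogenolysis must remove every benzyl group and the chlorine without touching the C4–aryl or C2–O1 bonds.

**24 to 22 + 14 (through 23).** Cut: H2 and H3 of unit 2 are removed first (back to the C2=C3 enol ether), then C4–C4a and O1–C2 of ring C of unit 2. Reason: these two bonds, not the interflavan bond, split the molecule into halves of equal size at the one ring whose configuration, series and 6/8 substitution are all unnatural. Gain: one ring, three stereocentres and the connectivity problem of ring A of unit 2 disappear, and eleven stereocentres fall to three plus five. Demand: the forward step must choose one face of C4, must react only at the ring that bears the free phenol, and must then deliver H3 and H2 anti to the C4 aryl group.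

**14 to 9 + 13.** Cut: the C3=C4 double bond of the enone. Reason: C4 becomes a formyl carbon on C8 of unit 3, so the "interflavan" bond C4–C8 already exists as an aryl–CHO bond. Gain: a two-carbon ketone building block that serves units 1 and 2 alike. Demand: a condensation at a di-ortho-alkoxy, electron-rich aldehyde.

**9 to 7.** Cut: C8(unit 3)–CHO. Reason: the bromine that caps C8 during the coupling becomes the handle for the formyl group. Gain: no extra regiochemical step. Demand: metalation at C–Br only, with the C–Cl bond of unit 4 untouched.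

**7 to 4 + 6.** Cut: C4(unit 3)–C6(unit 4). Reason: this is the only bond with the natural 3,4-trans geometry, so the classical cationic coupling fits it. Gain: two monomers from one parent. Demand: C6 attack, enforced by a halogen at C8 of each partner.

**4 and 6 to 3, 2 and 1.** Cut: C8–Cl; C8–Br and C4–O (through 5); five O–benzyl bonds. Reason and gain: both lower units, with four of the eleven stereocentres, come from one chiral-pool compound. Demand: C8-selective halogenation and 4β-selective oxidation.

**22 to 21, then to 18 + 19 (through 20).** Cut: the O–allyl bond; then, as above, H2/H3, C4–C4a and O1–C2 of ring C of unit 1. Reason: the same annulation on small achiral partners sets the first all-cis triad and rehearses the key step. Gain: unit 1 falls to a symmetric phenol and an achiral enone. Demand: enantioselection by the catalyst alone.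

**18 to 17 + 13; 17 to 16 to 15.** Cut: C3=C4 of the enone; two O–benzyl bonds and one O–allyl bond. Reason: the aldehyde carbon lies between the two oxygens that become O5 and O7 of unit 2 and para to the oxygen that becomes O1, so the 4→6 bond is fixed by the symmetry of the starting aldehyde. Demand: the para oxygen must be marked selectively.

**13 to 10 + 11.** Cut: aryl–C(=O). Reason: ring B plus C2 and C3 with its oxygen are obtained in one acylation. Demand: no over-addition.

## Other disconnections considered

**Alternative 1:** (the first that comes to mind) Cut all three C4–aryl interflavan bonds. The forward key step is Lewis-acid ionisation of a C4-alkoxyflavan such as A1 and Friedel–Crafts capture by a C8-capped lower unit, iterated from the bottom up. The C4 cation of a 2,3-cis flavan is shielded on one face by its 3-oxygen substituent, so the aryl group enters trans to it and the coupling should lead to the 3,4-trans dimer A2. Two of the three bonds of the target are 3,4-cis, and this bias belongs to the substrate, not to the promoter. The plan also needs the unnatural enantiomer of the monomer for unit 2. It is therefore kept only for the one bond it fits (step 6).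

**Alternative 2:** Cut the same bonds at the ketone level. A C6- or C8-lithiated lower fragment is added to a flavan-4-one, and the tertiary carbinol is then ionised and reduced, so that hydride rather than aryl enters anti to the 3-oxygen and the aryl group ends up cis. The stereochemical logic is sound, but unit 2 would have to be A3, a compound of the ent series that is at once a C4 ketone and a C6 halide. Electrophilic halogenation of such rings goes to C8, the ketone and the organolithium site cannot coexist in one unit, and each unit costs two oxidation steps plus addition and reduction in a fully linear order. The chosen plan is convergent, needs no ent-series chiral pool and gets C6 from symmetry.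

**Alternative 3:** Flatten ring C of units 1 and 2 to the flavonol level. A lithiated ring A fragment is added to the carbonyl of A4, the adduct is ionised to the 4-arylflavylium salt A5, and the pyrylium ring is reduced on one face under a chiral counter-anion. One achiral block would serve both enantiomeric series and all three centres would be set as a group. There are three drawbacks:

- The carbonyl is a vinylogous ester flanked by O3 and O5 substituents.
- The perpendicular di-ortho-substituted aryl group shields both faces of C4, so the site and face of the first hydride are hard to predict.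
- Unit 2 again needs a C6 metal on a ring that carries a carbonyl, which forces a linear order and three different halogens.

Key step: step 15

Assumption: the stereodescriptors of the SMILES are taken at face value; α/β follow proanthocyanidin usage (the 2-aryl group of a (2R)-flavan is α).
Assumption: the sense of induction of the chiral acid cannot be derived a priori. The enantiomer that gives the 4α adduct is meant in step 13 and the one that gives the 4β adduct in step 15, and a trial shows which is which.

## Steps

Step 1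
Reactants: 1 (−)-epicatechin
Product: 2 5,7,3',4'-tetra-O-benzyl-(−)-epicatechin
Conditions: BnBr (4.4 equiv), K2CO3, DMF, 0 °C to rt
Reagents that add atoms: benzyl bromide, BrCc1ccccc1
Why: Williamson etherification; only the four phenols are deprotonated by K2CO3, the secondary 3-OH stays free, and the mild base and low temperature avoid epimerisation at C2.

Step 2
Reactants: 2 5,7,3',4'-tetra-O-benzyl-(−)-epicatechin
Product: 3 3,5,7,3',4'-penta-O-benzyl-(−)-epicatechin
Conditions: NaH, BnBr, Bu4NI (cat.), DMF, 0 °C to rt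
Reagents that add atoms: benzyl bromide, BrCc1ccccc1
Why: Williamson etherification of the alkoxide; with all phenols capped no quinone methide can form, so C2 and C3 are safe in strong base.

Step 3
Reactants: 3 3,5,7,3',4'-penta-O-benzyl-(−)-epicatechin
Product: 4 8-chloro-3,5,7,3',4'-penta-O-benzyl-(−)-epicatechin
Conditions: NCS (1.05 equiv), CH2Cl2, −20 °C to rt
Reagents that add atoms: N-chlorosuccinimide, O=C1CCC(=O)N1Cl
Why: Electrophilic aromatic halogenation; C8 (flanked by O1 and one benzyloxy group) is the most reactive and least hindered position of a 5,7-di-O-benzylflavan. The chlorine blocks C8 in steps 6 and 15 and is inert to t-BuLi in step 7.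

Step 4
Reactants: 3 3,5,7,3',4'-penta-O-benzyl-(−)-epicatechin
Product: 5 8-bromo-3,5,7,3',4'-penta-O-benzyl-(−)-epicatechin
Conditions: NBS (1.0 equiv), CH2Cl2, −78 °C to 0 °C
Reagents that add atoms: N-bromosuccinimide, O=C1CCC(=O)N1Br
Why: C8-selective electrophilic bromination of benzylated flavan-3-ols; the bromine is first a cap against self-condensation and later the handle for C4 of unit 2.

Step 5
Reactants: 5 8-bromo-3,5,7,3',4'-penta-O-benzyl-(−)-epicatechin
Product: 6 8-bromo-4β-(2-ethoxyethoxy)-3,5,7,3',4'-penta-O-benzyl-(−)-epicatechin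
Conditions: DDQ (2 equiv), 2-ethoxyethanol (5 equiv), CH2Cl2, rt
Reagents that add atoms: 2-ethoxyethanol, CCOCCO
Why: DDQ benzylic oxidation: hydride abstraction at C4 gives a cation stabilised by the 5,7-dialkoxy ring. The alcohol adds anti to the 3-benzyloxy group, which sets the 4β (3,4-trans) configuration.

Step 6
Reactants: 4 8-chloro-penta-O-benzylepicatechin (3 equiv); 6 8-bromo-4β-(2-ethoxyethoxy)-penta-O-benzylepicatechin
Product: 7 deca-O-benzyl 8-bromoepicatechin-(4β→6)-8-chloroepicatechin
Conditions: TMSOTf (0.2 equiv), CH2Cl2, −78 °C to −40 °C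
Reagents that add atoms: none
Why: Cationic Friedel–Crafts interflavan coupling with halogen caps: C6 is the only free position on ring A of 4, the bromine shuts off C8 of 6, and the excess of 4 outcompetes C6 of 6. The nucleophile enters anti to the 3-benzyloxy group, which gives the natural 3,4-trans 4β bond.

Step 7
Reactants: 7 deca-O-benzyl 8-bromoepicatechin-(4β→6)-8-chloroepicatechin
Product: 9 deca-O-benzyl 8-formylepicatechin-(4β→6)-8-chloroepicatechin, via aryllithium 8 (not isolated)
Conditions: t-BuLi (2.1 equiv), THF, −78 °C; then DMF, −78 °C to 0 °C; then H2O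
Reagents that add atoms: N,N-dimethylformamide, CN(C)C=O; tert-butyllithium, [Li]C(C)(C)C (lithium of 8 only)
Why: Bromine–lithium exchange is far faster than chlorine–lithium exchange, so only C8 of unit 3 is metalated; trapping with DMF (Bouveault aldehyde synthesis) installs the carbon that becomes C4 of unit 2.

Step 8
Reactants: 10 4-bromo-1,2-bis(benzyloxy)benzene; 11 2-(benzyloxy)-N-methoxy-N-methylacetamide
Product: 13 2-(benzyloxy)-1-[3,4-bis(benzyloxy)phenyl]ethan-1-one, via aryllithium 12 (not isolated)
Conditions: n-BuLi (1.05 equiv), THF, −78 °C; then 11, −78 °C to 0 °C; then H2O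
Reagents that add atoms: n-butyllithium, [Li]CCCC (lithium of 12 only)
Why: Weinreb ketone synthesis; the chelated tetrahedral adduct prevents a second addition.

Step 9
Reactants: 9 deca-O-benzyl 8-formylepicatechin-(4β→6)-8-chloroepicatechin; 13 2-(benzyloxy)-1-[3,4-bis(benzyloxy)phenyl]ethan-1-one
Product: 14 lower α-benzyloxychalcone, (Z)-enone with its β-carbon on C8 of unit 3
Conditions: KOH, EtOH–THF, 40 °C
Reagents that add atoms: none
Why: Claisen–Schmidt condensation, known for 2,4,6-trialkoxybenzaldehydes and for α-alkoxyacetophenones; the fully benzylated flavan units are base-stable. The (Z)-isomer (aryl trans to carbonyl) is the thermodynamic one, and the geometry is lost again in the cation of step 15.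

Step 10
Reactants: 15 2,4,6-trihydroxybenzaldehyde
Product: 16 4-(allyloxy)-2,6-dihydroxybenzaldehyde
Conditions: allyl bromide (1.0 equiv), K2CO3 (1.1 equiv), acetone, 0 °C to rt
Reagents that add atoms: allyl bromide, C=CCBr
Why: Williamson etherification; the 4-OH is the only hydroxyl not hydrogen-bonded to the formyl group and is the most acidic, so it is alkylated first. This marks the oxygen that becomes O1 of unit 2.

Step 11
Reactants: 16 4-(allyloxy)-2,6-dihydroxybenzaldehyde
Product: 17 4-(allyloxy)-2,6-bis(benzyloxy)benzaldehyde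
Conditions: BnBr (2.5 equiv), K2CO3, DMF, 60 °C
Reagents that add atoms: benzyl bromide, BrCc1ccccc1
Why: Williamson etherification under forcing conditions overcomes the chelation of the two ortho hydroxyls; these oxygens become O5 and O7 of unit 2.

Step 12
Reactants: 17 4-(allyloxy)-2,6-bis(benzyloxy)benzaldehyde; 13 2-(benzyloxy)-1-[3,4-bis(benzyloxy)phenyl]ethan-1-one
Product: 18 upper α-benzyloxychalcone, (Z)-3-[4-(allyloxy)-2,6-bis(benzyloxy)phenyl]-2-(benzyloxy)-1-[3,4-bis(benzyloxy)phenyl]prop-2-en-1-one
Conditions: KOH, EtOH–THF, rt to 40 °C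
Reagents that add atoms: none
Why: Claisen–Schmidt condensation as in step 9; allyl and benzyl aryl ethers are inert to hydroxide.

Step 13
Reactants: 18 upper α-benzyloxychalcone; 19 3,5-bis(benzyloxy)phenol (1.5 equiv)
Product: 21 (2R,3R,4R)-3,5,7-tris(benzyloxy)-2-[3,4-bis(benzyloxy)phenyl]-4-[4-(allyloxy)-2,6-bis(benzyloxy)phenyl]chroman (all-cis, 4α-aryl), via flav-2-ene 20 (not isolated)
Conditions: 3,3'-bis(2,4,6-triisopropylphenyl)-1,1'-binaphthalene-2,2'-diyl N-(trifluoromethylsulfonyl)phosphoramidate (10 mol %, whichever enantiomer gives the (4R)-chromene 20), 4 Å molecular sieves, toluene–CH2Cl2, −20 °C to rt; then Bu3SnH (4 equiv), CF3CO2H (3 equiv, slow addition), CH2Cl2, −40 °C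
Reagents that add atoms: none
Why: Proposed new method: the chiral acid protonates the enone of 18 to a cation delocalised into the trialkoxyphenyl ring and held as a contact ion pair while its P=O binds the OH of 19, so the ortho carbon of 19 attacks one face of C4 (Friedel–Crafts conjugate addition); the phenol then closes ring C on the ketone (6-exo-trig hemiketal) and loss of water gives 20, whereas para attack cannot cyclise and reverts. In 20 the C4 aryl group stands pseudo-axial over the α face, so the proton enters C3 and then the hydride enters C2 of the ring B stabilised oxocarbenium ion from the β face, which gives the 2,3-cis-3,4-cis triad, and the very fast hydride donor traps the cation before H3 can be lost again. The closest known reaction types are the acid-catalysed phenol–chalcone annulation to 2,4-diaryl-4H-chromenes, the chiral phosphoric acid catalysed Friedel–Crafts/cyclisation of phenols and naphthols with activated enones, and the ionic hydrogenation of enol ethers and of 4-arylflavan-4-yl cations with silanes or stannanes.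

Step 14
Reactants: 21 all-cis 4α-[4-(allyloxy)-2,6-bis(benzyloxy)phenyl]-penta-O-benzylepicatechin
Product: 22 all-cis 4α-[2,6-bis(benzyloxy)-4-hydroxyphenyl]-penta-O-benzylepicatechin
Conditions: Pd(PPh3)4 (5 mol %), morpholine (5 equiv), THF, rt
Reagents that add atoms: none
Why: Tsuji–Trost type deallylation; zerovalent palladium ionises the allyl aryl ether to a π-allyl complex that morpholine captures. Benzyl ethers and all stereocentres are untouched, and the single free phenol is the future O1 of unit 2.

Step 15
Reactants: 22 all-cis 4α-[2,6-bis(benzyloxy)-4-hydroxyphenyl]-penta-O-benzylepicatechin; 14 lower α-benzyloxychalcone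
Product: 24 icosa-O-benzyl 8-chloro tetramer, via flav-2-ene 23 (not isolated)
Conditions: 3,3'-bis(2,4,6-triisopropylphenyl)-1,1'-binaphthalene-2,2'-diyl N-(trifluoromethylsulfonyl)phosphoramidate (15 mol %, of the handedness required for 23), 4 Å molecular sieves, toluene–CH2Cl2, −20 °C to rt; then Bu3SnH (4 equiv), CF3CO2H (3 equiv, slow addition), CH2Cl2, −40 °C
Reagents that add atoms: none
Why: Proposed new method: the chiral acid protonates the enone oxygen of 14 to a cation delocalised from C2 over C4 into ring A of unit 3, paired with the chiral anion whose P=O at the same time binds the only free phenol of 22. The carbon ortho to that phenol attacks C4 (Friedel–Crafts conjugate addition, C4–C4a bond), the phenol oxygen adds to the C2 ketone (6-exo-trig hemiketal, O1–C2 bond) and loss of water gives the 4H-chromene 23, so ring C of unit 2 is closed by a formal (3+3) annulation in which neither new bond is an interflavan bond. C4 is controlled by the ion pair, and the antipode of the acid of step 13 is used because units 1 and 2 have opposite sense, so unit 3 is placed on the β face. In 23 the C4 aryl group stands pseudo-axial on the boat-shaped 4H-pyran, as 4-aryl groups do in 4H-pyrans and 1,4-dihydropyridines, and covers the β face of C2=C3. CF3CO2H therefore protonates C3 from the α face (C3 controlled by C4) to give the 2-aryl oxocarbenium ion stabilised by ring B, and Bu3SnH delivers hydride to C2 from the same α face (C2 controlled by C3 and C4), fast enough to outrun loss of H3, so H2, H3 and H4 are all α and the three substituents all β. The site selectivity needed is secured by the substrate: only ring A of unit 2 has a free OH, its para carbon is occupied by C4 of unit 1, its two ortho carbons are exchanged by rotation about the C4(unit 1)–C6(unit 2) bond, C8 of unit 4 is chlorinated, and attack by any benzylated ring cannot cyclise and is reversible. The only irreversible exit thus fixes O1 para to C6, that is the 4→6/4→8 pattern around ring A of unit 2. The closest known reaction types are those named under step 13.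

Step 16
Reactants: 24 icosa-O-benzyl 8-chloro tetramer
Product: 25 target
Conditions: H2 (1–4 bar), Pd(OH)2/C, Et3N (1.5 equiv), THF–MeOH–H2O, rt; filtration and lyophilisation under argon
Reagents that add atoms: none
Why: Catalytic hydrogenolysis of benzyl ethers with concurrent hydrodehalogenation of the aryl chloride, as is usual for halogen-capped benzylated oligomers. The amine takes up the HCl that would otherwise cleave the C4–aryl bonds, and no stereocentre is touched.

## Compound list

1 | (−)-epicatechin | Oc1cc(O)c2c(c1)O[C@H](c1ccc(O)c(O)c1)[C@H](O)C2 | starting material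
2 | 5,7,3',4'-tetra-O-benzyl-(−)-epicatechin | O(Cc5ccccc5)c1cc(OCc5ccccc5)c2c(c1)O[C@H](c4ccc(OCc5ccccc5)c(OCc5ccccc5)c4)[C@H](O)C2 | intermediate
3 | 3,5,7,3',4'-penta-O-benzyl-(−)-epicatechin | O(Cc5ccccc5)c1cc(OCc5ccccc5)c2c(c1)O[C@H](c4ccc(OCc5ccccc5)c(OCc5ccccc5)c4)[C@H](OCc5ccccc5)C2 | intermediate
4 | 8-chloro-penta-O-benzyl-(−)-epicatechin | O(Cc5ccccc5)c1cc(OCc5ccccc5)c2c(c1Cl)O[C@H](c4ccc(OCc5ccccc5)c(OCc5ccccc5)c4)[C@H](OCc5ccccc5)C2 | intermediate
5 | 8-bromo-penta-O-benzyl-(−)-epicatechin | O(Cc5ccccc5)c1cc(OCc5ccccc5)c2c(c1Br)O[C@H](c4ccc(OCc5ccccc5)c(OCc5ccccc5)c4)[C@H](OCc5ccccc5)C2 | intermediate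
6 | 8-bromo-4β-(2-ethoxyethoxy)-penta-O-benzyl-(−)-epicatechin | O(Cc5ccccc5)c1cc(OCc5ccccc5)c2c(c1Br)O[C@H](c4ccc(OCc5ccccc5)c(OCc5ccccc5)c4)[C@H](OCc5ccccc5)[C@H]2OCCOCC | intermediate
7 | deca-O-benzyl 8-bromoepicatechin-(4β→6)-8-chloroepicatechin | Brc1c(OCc5ccccc5)cc(OCc5ccccc5)c3c1O[C@H](c4ccc(OCc5ccccc5)c(OCc5ccccc5)c4)[C@H](OCc5ccccc5)[C@H]3c1c(OCc5ccccc5)c(Cl)c3c(c1OCc5ccccc5)C[C@@H](OCc5ccccc5)[C@@H](c4ccc(OCc5ccccc5)c(OCc5ccccc5)c4)O3 | intermediate
8 | 8-lithio analogue of 7 (lithium at C8 of unit 3) | [Li]c1c(OCc5ccccc5)cc(OCc5ccccc5)c3c1O[C@H](c4ccc(OCc5ccccc5)c(OCc5ccccc5)c4)[C@H](OCc5ccccc5)[C@H]3c1c(OCc5ccccc5)c(Cl)c3c(c1OCc5ccccc5)C[C@@H](OCc5ccccc5)[C@@H](c4ccc(OCc5ccccc5)c(OCc5ccccc5)c4)O3 | intermediate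
9 | deca-O-benzyl 8-formylepicatechin-(4β→6)-8-chloroepicatechin | O=Cc1c(OCc5ccccc5)cc(OCc5ccccc5)c3c1O[C@H](c4ccc(OCc5ccccc5)c(OCc5ccccc5)c4)[C@H](OCc5ccccc5)[C@H]3c1c(OCc5ccccc5)c(Cl)c3c(c1OCc5ccccc5)C[C@@H](OCc5ccccc5)[C@@H](c4ccc(OCc5ccccc5)c(OCc5ccccc5)c4)O3 | intermediate
10 | 4-bromo-1,2-bis(benzyloxy)benzene | Brc1ccc(OCc2ccccc2)c(OCc2ccccc2)c1 | starting material
11 | 2-(benzyloxy)-N-methoxy-N-methylacetamide | CON(C)C(=O)COCc1ccccc1 | starting material
12 | 3,4-bis(benzyloxy)phenyllithium | [Li]c1ccc(OCc2ccccc2)c(OCc2ccccc2)c1 | intermediate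
13 | 2-(benzyloxy)-1-[3,4-bis(benzyloxy)phenyl]ethan-1-one | O=C(COCc1ccccc1)c1ccc(OCc2ccccc2)c(OCc2ccccc2)c1 | intermediate
14 | lower α-benzyloxychalcone ((Z)-enone on C8 of unit 3) | O=C(c4ccc(OCc5ccccc5)c(OCc5ccccc5)c4)/C(OCc5ccccc5)=C/c1c(OCc5ccccc5)cc(OCc5ccccc5)c3c1O[C@H](c4ccc(OCc5ccccc5)c(OCc5ccccc5)c4)[C@H](OCc5ccccc5)[C@H]3c1c(OCc5ccccc5)c(Cl)c3c(c1OCc5ccccc5)C[C@@H](OCc5ccccc5)[C@@H](c4ccc(OCc5ccccc5)c(OCc5ccccc5)c4)O3 | intermediate
15 | 2,4,6-trihydroxybenzaldehyde | O=Cc1c(O)cc(O)cc1O | starting material
16 | 4-(allyloxy)-2,6-dihydroxybenzaldehyde | O=Cc1c(O)cc(OCC=C)cc1O | intermediate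
17 | 4-(allyloxy)-2,6-bis(benzyloxy)benzaldehyde | O=Cc1c(OCc2ccccc2)cc(OCC=C)cc1OCc2ccccc2 | intermediate
18 | upper α-benzyloxychalcone, (Z) | O=C(c4ccc(OCc5ccccc5)c(OCc5ccccc5)c4)/C(OCc5ccccc5)=C/c1c(OCc5ccccc5)cc(OCC=C)cc1OCc5ccccc5 | intermediate
19 | 3,5-bis(benzyloxy)phenol | Oc1cc(OCc2ccccc2)cc(OCc2ccccc2)c1 | starting material
20 | (4R)-4-[4-(allyloxy)-2,6-bis(benzyloxy)phenyl]-3,5,7-tris(benzyloxy)-2-[3,4-bis(benzyloxy)phenyl]-4H-chromene | O(Cc5ccccc5)c1cc(OCc5ccccc5)c2c(c1)OC(c4ccc(OCc5ccccc5)c(OCc5ccccc5)c4)=C(OCc5ccccc5)[C@@H]2c1c(OCc5ccccc5)cc(OCC=C)cc1OCc5ccccc5 | intermediate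
21 | (2R,3R,4R) all-cis 4α-[4-(allyloxy)-2,6-bis(benzyloxy)phenyl]-penta-O-benzylepicatechin | O(Cc5ccccc5)c1cc(OCc5ccccc5)c2c(c1)O[C@H](c4ccc(OCc5ccccc5)c(OCc5ccccc5)c4)[C@H](OCc5ccccc5)[C@@H]2c1c(OCc5ccccc5)cc(OCC=C)cc1OCc5ccccc5 | intermediate
22 | (2R,3R,4R) all-cis 4α-[2,6-bis(benzyloxy)-4-hydroxyphenyl]-penta-O-benzylepicatechin | O(Cc5ccccc5)c1cc(OCc5ccccc5)c2c(c1)O[C@H](c4ccc(OCc5ccccc5)c(OCc5ccccc5)c4)[C@H](OCc5ccccc5)[C@@H]2c1c(OCc5ccccc5)cc(O)cc1OCc5ccccc5 | intermediate
23 | tetramer with unit 2 as 3-benzyloxyflav-2-ene (unit 3 on the β face of C4) | O(Cc5ccccc5)c1cc(OCc5ccccc5)c2c(c1)O[C@H](c4ccc(OCc5ccccc5)c(OCc5ccccc5)c4)[C@H](OCc5ccccc5)[C@@H]2c1c(OCc5ccccc5)cc2c(c1OCc5ccccc5)[C@H](c1c(OCc5ccccc5)cc(OCc5ccccc5)c3c1O[C@H](c4ccc(OCc5ccccc5)c(OCc5ccccc5)c4)[C@H](OCc5ccccc5)[C@H]3c1c(OCc5ccccc5)c(Cl)c3c(c1OCc5ccccc5)C[C@@H](OCc5ccccc5)[C@@H](c4ccc(OCc5ccccc5)c(OCc5ccccc5)c4)O3)C(OCc5ccccc5)=C(c4ccc(OCc5ccccc5)c(OCc5ccccc5)c4)O2 | intermediate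
24 | icosa-O-benzyl 8-chloro tetramer | O(Cc5ccccc5)c1cc(OCc5ccccc5)c2c(c1)O[C@H](c4ccc(OCc5ccccc5)c(OCc5ccccc5)c4)[C@H](OCc5ccccc5)[C@@H]2c1c(OCc5ccccc5)cc2c(c1OCc5ccccc5)[C@H](c1c(OCc5ccccc5)cc(OCc5ccccc5)c3c1O[C@H](c4ccc(OCc5ccccc5)c(OCc5ccccc5)c4)[C@H](OCc5ccccc5)[C@H]3c1c(OCc5ccccc5)c(Cl)c3c(c1OCc5ccccc5)C[C@@H](OCc5ccccc5)[C@@H](c4ccc(OCc5ccccc5)c(OCc5ccccc5)c4)O3)[C@H](OCc5ccccc5)[C@H](c4ccc(OCc5ccccc5)c(OCc5ccccc5)c4)O2 | intermediate
25 | CNP0120618.3 | Oc1cc(O)c2c(c1)O[C@H](c1ccc(O)c(O)c1)[C@H](O)[C@@H]2c1c(O)cc2c(c1O)[C@H](c1c(O)cc(O)c3c1O[C@H](c1ccc(O)c(O)c1)[C@H](O)[C@H]3c1c(O)cc3c(c1O)C[C@@H](O)[C@@H](c1ccc(O)c(O)c1)O3)[C@H](O)[C@H](c1ccc(O)c(O)c1)O2 | target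

## Step count and least certain steps

Total step count: 16. Longest linear sequence: 9 steps (1, 2, 4, 5, 6, 7, 9, 15, 16).

**Step 15 (key step).** The most likely failure is poor facial selectivity at C4, because two large chiral partners must fit the pocket of the acid and their own bias may oppose it. Behind that come two further risks. Bond formation is slow at a carbon flanked by four ortho oxygens, which leaves time for acid cleavage of the C4(unit 1)–C6(unit 2) bond para to the free phenol. Kinetic control at C3 is also lost if the oxocarbenium ion sheds H3 before hydride arrives.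

The fallback uses known chemistry and moves the stereo-determining event from C–C to C–H bond formation. From 22 and 14 the annulation is run with an achiral acid (diphenyl phosphate), the known phenol–chalcone condensation, which should give 23 together with the unit 2 C4-epimeric flav-2-ene F1. The mixture is oxidised at low temperature with DDQ (1 equiv) and HBF4·OEt2 to the single planar 4-arylflavylium tetrafluoroborate F2, since the 4H-chromene C4–H is by far the best hydride donor in the molecule. F2 is then reduced with diethyl 2,6-dimethyl-1,4-dihydropyridine-3,5-dicarboxylate under a chiral 3,3'-disubstituted binaphthyl hydrogen phosphate, the known enantioselective 1,4-reduction of 2,4-diaryl-1-benzopyrylium ions. This returns to 23, which is carried on to 24 by the second half of step 15.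

**Step 13.** The most likely failure is insufficient enantioselection, because the ion pair has only the phenol hydrogen bond as a second contact. Para attack on 19 may also slow the funnel to 20.

The fallback uses known chemistry from the chiral pool, which is possible because unit 1 belongs to the natural (2R,3R) series. From 3, DDQ in wet CH2Cl2–THF gives the 4β-alcohol F3, and Dess–Martin oxidation gives the flavan-4-one F4. Separately 19 is silylated (i-Pr3SiCl, imidazole) to the silyl ether F5. This is lithiated by n-BuLi between its two benzyloxy groups, the silyloxy group being bulky and non-directing, to the aryllithium F6. Addition of F6 to F4 anti to the 3-benzyloxy group gives the tertiary carbinol F7. Bu3SnH/CF3CO2H ionises F7 and delivers hydride from the β face, which leaves the aryl group cis to O3 in the all-cis silyl ether F8, and Bu4NF then returns to 22. Material made this way also serves to assign the sense of induction of the acid.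

**Step 6.** The most likely failure is self-condensation of the electrophile through its own free C6, which is about as nucleophilic as C6 of 4, together with slow capture at a position flanked by two benzyloxy groups.

The fallback replaces the bromine cap by the formyl group that is needed anyway, which deactivates ring A of the electrophile. From 6, bromine–lithium exchange gives the 8-lithio ether F9, and DMF gives the 8-formyl-4β-(2-ethoxyethoxy) monomer F10. F10 is coupled with 4 under TMSOTf and returns directly to 9, so that 7 and step 7 are bypassed.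

**Step 9.** The most likely failure is an unfavourable aldol equilibrium and slow dehydration at a hindered, strongly donor-substituted aldehyde.

The fallback forms the aryl–C4 bond instead of the C3=C4 bond. From 13, heating with N,N-dimethylformamide dimethyl acetal gives the enaminone F11. The aryllithium 8, generated from 7 as in step 7, adds to its β-carbon with loss of the amide ion (the known addition–elimination of organolithiums on β-aminovinyl ketones) and returns to 14.

**Step 16.** The most likely failures are incomplete hydrodechlorination of the electron-rich aryl chloride, reductive opening of C2–O1 bonds once conditions are forced, and oxidation of the free polyphenol during handling.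

The fallback separates the two tasks. From 24, palladium-catalysed transfer hydrodechlorination (Pd(OAc)2, dicyclohexyl(2',4',6'-triisopropylbiphenyl-2-yl)phosphane, HCO2K, dioxane–H2O, 80 °C) gives the chlorine-free icosa-O-benzyl tetramer F12. This is then debenzylated under mild neutral conditions (H2, Pd(OH)2/C) to 25.

## Further compounds

F1 | step 15 | unit 2 C4-epimeric flav-2-ene (epimer of 23) | O(Cc5ccccc5)c1cc(OCc5ccccc5)c2c(c1)O[C@H](c4ccc(OCc5ccccc5)c(OCc5ccccc5)c4)[C@H](OCc5ccccc5)[C@@H]2c1c(OCc5ccccc5)cc2c(c1OCc5ccccc5)[C@@H](c1c(OCc5ccccc5)cc(OCc5ccccc5)c3c1O[C@H](c4ccc(OCc5ccccc5)c(OCc5ccccc5)c4)[C@H](OCc5ccccc5)[C@H]3c1c(OCc5ccccc5)c(Cl)c3c(c1OCc5ccccc5)C[C@@H](OCc5ccccc5)[C@@H](c4ccc(OCc5ccccc5)c(OCc5ccccc5)c4)O3)C(OCc5ccccc5)=C(c4ccc(OCc5ccccc5)c(OCc5ccccc5)c4)O2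
F2 | step 15 | 4-arylflavylium tetrafluoroborate (unit 2 as pyrylium ring) | O(Cc5ccccc5)c1cc(OCc5ccccc5)c2c(c1)O[C@H](c4ccc(OCc5ccccc5)c(OCc5ccccc5)c4)[C@H](OCc5ccccc5)[C@@H]2c1c(OCc5ccccc5)cc2c(c1OCc5ccccc5)c(-c1c(OCc5ccccc5)cc(OCc5ccccc5)c3c1O[C@H](c4ccc(OCc5ccccc5)c(OCc5ccccc5)c4)[C@H](OCc5ccccc5)[C@H]3c1c(OCc5ccccc5)c(Cl)c3c(c1OCc5ccccc5)C[C@@H](OCc5ccccc5)[C@@H](c4ccc(OCc5ccccc5)c(OCc5ccccc5)c4)O3)c(OCc5ccccc5)c(-c4ccc(OCc5ccccc5)c(OCc5ccccc5)c4)[o+]2.F[B-](F)(F)F
F3 | step 13 | 4β-hydroxy-penta-O-benzylepicatechin | O(Cc5ccccc5)c1cc(OCc5ccccc5)c2c(c1)O[C@H](c4ccc(OCc5ccccc5)c(OCc5ccccc5)c4)[C@H](OCc5ccccc5)[C@H]2O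
F4 | step 13 | 2,3-cis-penta-O-benzylflavan-4-one of the (2R) series | O(Cc5ccccc5)c1cc(OCc5ccccc5)c2c(c1)O[C@H](c4ccc(OCc5ccccc5)c(OCc5ccccc5)c4)[C@H](OCc5ccccc5)C2=O
F5 | step 13 | [3,5-bis(benzyloxy)phenoxy]triisopropylsilane | CC(C)[Si](Oc1cc(OCc2ccccc2)cc(OCc2ccccc2)c1)(C(C)C)C(C)C
F6 | step 13 | 2,6-bis(benzyloxy)-4-(triisopropylsilyloxy)phenyllithium | CC(C)[Si](Oc1cc(OCc2ccccc2)c([Li])c(OCc2ccccc2)c1)(C(C)C)C(C)C
F7 | step 13 | 4β-aryl-4α-hydroxy tertiary carbinol | O(Cc5ccccc5)c1cc(OCc5ccccc5)c2c(c1)O[C@H](c4ccc(OCc5ccccc5)c(OCc5ccccc5)c4)[C@H](OCc5ccccc5)[C@@]2(O)c1c(OCc5ccccc5)cc(O[Si](C(C)C)(C(C)C)C(C)C)cc1OCc5ccccc5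
F8 | step 13 | all-cis 4α-aryl silyl ether | O(Cc5ccccc5)c1cc(OCc5ccccc5)c2c(c1)O[C@H](c4ccc(OCc5ccccc5)c(OCc5ccccc5)c4)[C@H](OCc5ccccc5)[C@@H]2c1c(OCc5ccccc5)cc(O[Si](C(C)C)(C(C)C)C(C)C)cc1OCc5ccccc5
F9 | step 6 | 8-lithio-4β-(2-ethoxyethoxy)-penta-O-benzylepicatechin | O(Cc5ccccc5)c1cc(OCc5ccccc5)c2c(c1[Li])O[C@H](c4ccc(OCc5ccccc5)c(OCc5ccccc5)c4)[C@H](OCc5ccccc5)[C@H]2OCCOCC
F10 | step 6 | 8-formyl-4β-(2-ethoxyethoxy)-penta-O-benzylepicatechin | O(Cc5ccccc5)c1cc(OCc5ccccc5)c2c(c1C=O)O[C@H](c4ccc(OCc5ccccc5)c(OCc5ccccc5)c4)[C@H](OCc5ccccc5)[C@H]2OCCOCC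
F11 | step 9 | (Z)-2-(benzyloxy)-3-(dimethylamino)-1-[3,4-bis(benzyloxy)phenyl]prop-2-en-1-one | CN(C)/C=C(OCc1ccccc1)/C(=O)c1ccc(OCc2ccccc2)c(OCc2ccccc2)c1
F12 | step 16 | chlorine-free icosa-O-benzyl tetramer | O(Cc5ccccc5)c1cc(OCc5ccccc5)c2c(c1)O[C@H](c4ccc(OCc5ccccc5)c(OCc5ccccc5)c4)[C@H](OCc5ccccc5)[C@@H]2c1c(OCc5ccccc5)cc2c(c1OCc5ccccc5)[C@H](c1c(OCc5ccccc5)cc(OCc5ccccc5)c3c1O[C@H](c4ccc(OCc5ccccc5)c(OCc5ccccc5)c4)[C@H](OCc5ccccc5)[C@H]3c1c(OCc5ccccc5)cc3c(c1OCc5ccccc5)C[C@@H](OCc5ccccc5)[C@@H](c4ccc(OCc5ccccc5)c(OCc5ccccc5)c4)O3)[C@H](OCc5ccccc5)[C@H](c4ccc(OCc5ccccc5)c(OCc5ccccc5)c4)O2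
A1 | alternative 1 | 4β-(2-ethoxyethoxy)-penta-O-benzylepicatechin | O(Cc5ccccc5)c1cc(OCc5ccccc5)c2c(c1)O[C@H](c4ccc(OCc5ccccc5)c(OCc5ccccc5)c4)[C@H](OCc5ccccc5)[C@H]2OCCOCC
A2 | alternative 1 | deca-O-benzyl epicatechin-(4β→6)-8-bromo-ent-epicatechin (3,4-trans) | O(Cc5ccccc5)c1cc(OCc5ccccc5)c2c(c1)O[C@H](c4ccc(OCc5ccccc5)c(OCc5ccccc5)c4)[C@H](OCc5ccccc5)[C@H]2c1c(OCc5ccccc5)c(Br)c3c(c1OCc5ccccc5)C[C@H](OCc5ccccc5)[C@H](c4ccc(OCc5ccccc5)c(OCc5ccccc5)c4)O3
A3 | alternative 2 | 6-bromo-2,3-cis-penta-O-benzylflavan-4-one of the ent (2S) series | O(Cc5ccccc5)c1c(Br)c(OCc5ccccc5)c2c(c1)O[C@@H](c4ccc(OCc5ccccc5)c(OCc5ccccc5)c4)[C@@H](OCc5ccccc5)C2=O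
A4 | alternative 3 | 3,5,7,3',4'-penta-O-benzylquercetin | O=c1c(OCc5ccccc5)c(-c4ccc(OCc5ccccc5)c(OCc5ccccc5)c4)oc2cc(OCc5ccccc5)cc(OCc5ccccc5)c12
A5 | alternative 3 | 4-[4-(allyloxy)-2,6-bis(benzyloxy)phenyl]-3,5,7-tris(benzyloxy)-2-[3,4-bis(benzyloxy)phenyl]chromenylium trifluoroacetate | C=CCOc1cc(OCc5ccccc5)c(c(OCc5ccccc5)c1)-c1c(OCc5ccccc5)c(-c4ccc(OCc5ccccc5)c(OCc5ccccc5)c4)[o+]c2cc(OCc5ccccc5)cc(OCc5ccccc5)c12.[O-]C(=O)C(F)(F)F
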